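## Retrosynthetic overview
1. Target 8 comes from its hexamethyl ether 7; the six O-methyl groups are removed last.
2. 7 comes from bis-deoxybenzoin 4. Both pyranone rings close in one operation, each taking one carbon from 5. Only one oxygen beside each ketone is free, so ring P closes 8-linked and ring Q closes 6-linked.
3. 4 comes from biphenol 2 and two molecules of 3 by two-directional ortho-acylation.
4. Key step: 2 comes from two molecules of 1. The unsymmetrical 6,8'' bond is read as the ortho–para dehydrodimer of a single phenol, so no halide, boron reagent or isoflavone–isoflavone cross-coupling is needed.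
5. Ring order: the four benzene rings are bought, the biaryl bond is made first, and the two pyranone rings are made last and together.

Assumption: the SMILES has no stereocentre and gives no sense for the hindered 6,8'' axis, so the compound is made as drawn, with the axis unassigned (racemic pair of atropisomers).

## Route

Step 1
Reactants: 1 3,5-dimethoxyphenol (two molecules)
Product: 2 2',4,6,6'-tetramethoxybiphenyl-2,4'-diol (ring P = 2-hydroxy-4,6-dimethoxyphenyl; ring Q = 4-hydroxy-2,6-dimethoxyphenyl)
Conditions: FeCl3 (10 mol %), t-BuOOt-Bu (0.6 equiv, slow addition), HFIP, rt, stopped at about 70 % conversion; SiO2, 1 recovered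
Reagents that add atoms: none
Why: Proposed new method: iron-catalysed oxidative phenol coupling in HFIP (phenoxyl radical plus neutral phenol, then loss of two hydrogens and tautomerisation) is the closest known reaction type and ortho–para homocoupling is known for other phenols, but the ortho–para outcome for 1 is an extrapolation resting on three points, namely that the carbon para to OH is the most nucleophilic and most spin-rich site of 1 (it is where 1 is formylated), that para–para union would crowd four OMe groups around the new bond, and that ortho–para union is statistically doubled; no stereo-element arises because ring Q of 2 is symmetric.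

Step 2
Reactants: 2 2',4,6,6'-tetramethoxybiphenyl-2,4'-diol; 3 4-methoxyphenylacetic acid (2.5 equiv)
Product: 4 1,1'-(2,4'-dihydroxy-2',4,6,6'-tetramethoxybiphenyl-3,3'-diyl)bis[2-(4-methoxyphenyl)ethanone] (racemic axis)
Conditions: BF3·Et2O (as solvent), 85 °C, 3 h; then aq NaOAc
Reagents that add atoms: 4-methoxyphenylacetic acid (3), COc1ccc(CC(=O)O)cc1
Why: Two-directional BF3-promoted Friedel–Crafts acylation of a phenol by an arylacetic acid (the standard deoxybenzoin synthesis with Fries-type ortho delivery) puts each acyl group ortho to a free OH, because only that OH/OMe-flanked position gives the chelated ortho-hydroxyketone and it is less crowded than the OMe/OMe-flanked CH of ring P, just as 1 itself gives 2-hydroxy-4,6-dimethoxydeoxybenzoins; no stereocentre forms, but ring Q loses its symmetry, so the axis becomes stereogenic and 4 is racemic.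

Step 3
Reactants: 4 bis-deoxybenzoin; 5 N,N-dimethylformamide dimethyl acetal (6 equiv)
Product: 7 5,7-dimethoxy-3-(4-methoxyphenyl)-6-[5,7-dimethoxy-3-(4-methoxyphenyl)-4-oxo-4H-chromen-8-yl]-4H-chromen-4-one (6,8''-bigenistein hexamethyl ether; racemic axis), via bis-enaminone 6 (not isolated)
Conditions: 5, toluene, 100 °C, 4 h; then AcOH, 60 °C, 1 h
Reagents that add atoms: N,N-dimethylformamide dimethyl acetal (5), COC(OC)N(C)C
Why: This is the enaminone route to isoflavones (amide-acetal condensation of a 2-hydroxydeoxybenzoin, then intramolecular addition–elimination): each activated CH2 condenses with 5 to give 6 and the one free phenol beside each ketone displaces Me2NH, so ring P can only close to the 8-linked chromenone and ring Q only to the 6-linked one, since the other flanking oxygen is still a methyl ether; no stereocentre forms.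

Step 4
Reactants: 7 6,8''-bigenistein hexamethyl ether
Product: 8 5,7-dihydroxy-3-(4-hydroxyphenyl)-6-[5,7-dihydroxy-3-(4-hydroxyphenyl)-4-oxo-4H-chromen-8-yl]-4H-chromen-4-one (6,8''-bigenistein, CNP0184660.0)
Conditions: BBr3 (20 equiv), CH2Cl2, −78 °C to 40 °C, 24 h; then H2O, 0 °C
Reagents that add atoms: none
Why: Exhaustive BBr3 cleavage of aryl methyl ethers (bromide attack on the methyl of the boron-complexed ether) is the usual last step for hexamethyl ethers of carbon-linked biflavonoids, leaves the pyranones and the biaryl bond untouched, and, being anhydrous and held at or below 40 °C, avoids the Wessely–Moser ring opening and reclosure that hot aqueous acid would cause once the 5-OH groups are free, so the 6,8'' linkage is kept.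

## Compound list
1 | 3,5-dimethoxyphenol | COc1cc(O)cc(OC)c1 | starting material
2 | 2',4,6,6'-tetramethoxybiphenyl-2,4'-diol (ortho–para dimer of 1, achiral) | COc1cc(O)c(c(OC)c1)-c1c(OC)cc(O)cc1OC | intermediate
3 | 4-methoxyphenylacetic acid | COc1ccc(CC(=O)O)cc1 | starting material
4 | 1,1'-(2,4'-dihydroxy-2',4,6,6'-tetramethoxybiphenyl-3,3'-diyl)bis[2-(4-methoxyphenyl)ethanone], racemic axis | COc1ccc(CC(=O)c2c(OC)cc(OC)c(c2O)-c2c(OC)cc(O)c(C(=O)Cc3ccc(OC)cc3)c2OC)cc1 | intermediate
5 | N,N-dimethylformamide dimethyl acetal | COC(OC)N(C)C | starting material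
6 | bis-enaminone: 4 with each CH2 turned into C=CH–NMe2 (alkene geometry not fixed, both forms interconvert and both cyclise) | COc1ccc(cc1)C(=CN(C)C)C(=O)c1c(OC)cc(OC)c(c1O)-c1c(OC)cc(O)c(C(=O)C(=CN(C)C)c2ccc(OC)cc2)c1OC | intermediate (not isolated)
7 | 6,8''-bigenistein hexamethyl ether, racemic axis | O=c1c(-c2ccc(OC)cc2)coc2cc(OC)c(-c3c(OC)cc(OC)c4c(=O)c(-c5ccc(OC)cc5)coc34)c(OC)c12 | intermediate
8 | 6,8''-bigenistein | O=c1c(-c2ccc(O)cc2)coc2cc(O)c(-c3c(O)cc(O)c4c(=O)c(-c5ccc(O)cc5)coc34)c(O)c12 | target

## Count and risks
Total step count: 4. Longest linear sequence: 4 (1 → 2 → 4 → 7 → 8).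

**Step 1** is the most likely to fail. The ortho–ortho dimer or oligomers may dominate, and a realistic hope is 35–45 % of 2, which is the more polar dimer and is separable. The fallback drops oxidation chemistry and makes the same bond by polar 1,2-addition to a quinone. It sets out from 1 and comes back at 2.
- Compound 1 is protected (MOMCl, iPr2NEt, CH2Cl2) as 1,3-dimethoxy-5-(methoxymethoxy)benzene F1.
- n-BuLi (THF, 0 °C) lithiates it between OMOM and OMe to give [2,4-dimethoxy-6-(methoxymethoxy)phenyl]lithium F2.
- At −78 °C this adds to commercial 2,6-dimethoxy-1,4-benzoquinone at the carbonyl flanked by the two methoxy-bearing carbons. The other carbonyl is a doubly vinylogous ester and far less electrophilic. After NH4Cl quench the product is the para-quinol 4-[2,4-dimethoxy-6-(methoxymethoxy)phenyl]-4-hydroxy-3,5-dimethoxycyclohexa-2,5-dien-1-one F3.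
- Zn dust in AcOH removes the tertiary OH with aromatisation to 2,2',4',6-tetramethoxy-6'-(methoxymethoxy)biphenyl-4-ol F4.
- HCl in MeOH takes off the MOM group to give 2.

**Step 2** is second. The second acylation may stall. Hot BF3 may close the electron-rich 2-hydroxy-2'-methoxybiaryl to a dibenzofuran, or may cleave the OMe beside a new ketone, which would unlock the wrong ring closure. The fallback replaces electrophilic substitution by directed ortho-metalation under basic conditions. It sets out from 2 and comes back at 4.
- Compound 2 is converted (MOMCl, NaH, DMF) into 2',4,6,6'-tetramethoxy-2,4'-bis(methoxymethoxy)biphenyl F5.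
- The acyl donor N-methoxy-2-(4-methoxyphenyl)-N-methylacetamide F6 is made in one operation from commercial 4-methoxyphenylacetyl chloride and MeNHOMe·HCl in pyridine.
- s-BuLi/TMEDA (2.5 equiv, THF, −78 to −20 °C) lithiates F5 twice, each time at a CH lying between OMOM and OMe. This gives 3,3'-dilithio-2',4,6,6'-tetramethoxy-2,4'-bis(methoxymethoxy)biphenyl F7.
- F6 acylates F7 to 1,1'-[2',4,6,6'-tetramethoxy-2,4'-bis(methoxymethoxy)biphenyl-3,3'-diyl]bis[2-(4-methoxyphenyl)ethanone] F8.
- HCl in MeOH (40 °C) gives 4.

**Step 4** is third. The 7-OMe groups are vinylogous-ester oxygens and poor Lewis bases, so cleavage may stall, and the hexaphenol is hard to purify. The fallback changes the polarity of the cleavage and the mode of isolation. It sets out from 7 and comes back at 8.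
- BBr3 at room temperature is taken only as far as it goes easily, to 4',4''',5,5''-tetrahydroxy-7,7''-dimethoxy-6,8''-biisoflavone F9.
- The two remaining methyls are good substrates for attack by a soft nucleophile and are removed with NaSEt in DMF at 110 °C. The phenoxides present deactivate the pyranones towards ring opening.
- The crude product is acetylated (Ac2O, pyridine) to 6,8''-bigenistein hexaacetate F10, which is purified by chromatography and crystallisation.
- Acid methanolysis (HCl in MeOH, 40 °C) gives 8.

## Further compounds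
F1 | step 1 | 1,3-dimethoxy-5-(methoxymethoxy)benzene | COCOc1cc(OC)cc(OC)c1
F2 | step 1 | [2,4-dimethoxy-6-(methoxymethoxy)phenyl]lithium | [Li]c1c(OC)cc(OC)cc1OCOC
F3 | step 1 | 4-[2,4-dimethoxy-6-(methoxymethoxy)phenyl]-4-hydroxy-3,5-dimethoxycyclohexa-2,5-dien-1-one | COCOc1cc(OC)cc(OC)c1C1(O)C(OC)=CC(=O)C=C1OC
F4 | step 1 | 2,2',4',6-tetramethoxy-6'-(methoxymethoxy)biphenyl-4-ol | COCOc1cc(OC)cc(OC)c1-c1c(OC)cc(O)cc1OC
F5 | step 2 | 2',4,6,6'-tetramethoxy-2,4'-bis(methoxymethoxy)biphenyl | COCOc1cc(OC)cc(OC)c1-c1c(OC)cc(OCOC)cc1OC
F6 | step 2 | N-methoxy-2-(4-methoxyphenyl)-N-methylacetamide | COc1ccc(CC(=O)N(C)OC)cc1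
F7 | step 2 | 3,3'-dilithio-2',4,6,6'-tetramethoxy-2,4'-bis(methoxymethoxy)biphenyl | [Li]c1c(OC)cc(OC)c(c1OCOC)-c1c(OC)cc(OCOC)c([Li])c1OC
F8 | step 2 | 1,1'-[2',4,6,6'-tetramethoxy-2,4'-bis(methoxymethoxy)biphenyl-3,3'-diyl]bis[2-(4-methoxyphenyl)ethanone] | COCOc1c(C(=O)Cc2ccc(OC)cc2)c(OC)cc(OC)c1-c1c(OC)cc(OCOC)c(C(=O)Cc2ccc(OC)cc2)c1OC
F9 | step 4 | 4',4''',5,5''-tetrahydroxy-7,7''-dimethoxy-6,8''-biisoflavone | O=c1c(-c2ccc(O)cc2)coc2cc(OC)c(-c3c(OC)cc(O)c4c(=O)c(-c5ccc(O)cc5)coc34)c(O)c12
F10 | step 4 | 6,8''-bigenistein hexaacetate | O=c1c(-c2ccc(OC(C)=O)cc2)coc2cc(OC(C)=O)c(-c3c(OC(C)=O)cc(OC(C)=O)c4c(=O)c(-c5ccc(OC(C)=O)cc5)coc34)c(OC(C)=O)c12
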